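**Retrosynthetic overview**

1. The strategy rests on the central benzene ring. C4 (4-hydroxybenzyl), C5 (2-phenylethyl) and C6 (4-hydroxybenzyl) stand in a row, opposite the C1(OH)–C2(H)–C3(OH) half.
2. After three aryl ethers are unmasked, this ring is cut at C1–C2, C3–C4 and C1–C6 (Danheiser benzannulation). This gives a 2,3,4-trisubstituted cyclobutenone (C1, C4, C5, C6) and ethoxyacetylene (C2, C3).
3. The phenethyl arm is taken off the cyclobutenone by reversing an organometallic addition and carbonyl-transposing hydrolysis. This leads back to a 3-ethoxy-2,4-dibenzylcyclobutenone.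
4. The two benzyl arms are identical, so that four-membered ring is the thermal self-combination of one ynol ether. The ynol ether comes from ethoxyacetylene and 4-methoxybenzyl bromide.
5. Ring order: the three outer benzene rings are bought, the four-membered ring is made first, and the central benzene ring is made last by two-carbon ring expansion.

Key step: step 6

Remark: the target has no stereocentre. The sp3 ring carbons of the four-membered and cyclohexadienone intermediates are therefore carried as racemates or diastereomer mixtures and disappear on hydrolysis and aromatization.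

**Step 1**
Reactants: 1 ethoxyacetylene (commercial solution in hexanes); 2 4-methoxybenzyl bromide
Product: 4 1-ethoxy-3-(4-methoxyphenyl)prop-1-yne, via lithium ethoxyacetylide 3 (not isolated)
Conditions: 1 (1.1 equiv), n-BuLi (1.0 equiv), THF, −78 °C; CuBr·SMe2 (10 mol %), then 2 (1.05 equiv), −78 °C → rt; pH 7 work-up, filtration through basic alumina
Reagents that add atoms: none
Why: Copper-catalysed alkylation of a lithium acetylide (SN2 at a benzylic bromide): the base is kept below the amount of alkyne and the acetylide is used up by a slight excess of the very reactive bromide, so nothing basic remains to shift the propargylic–benzylic CH2 of 4 towards the allenyl ether.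

**Step 2**
Reactants: 4 1-ethoxy-3-(4-methoxyphenyl)prop-1-yne (two molecules)
Product: 6 3-ethoxy-2,4-bis(4-methoxybenzyl)cyclobut-2-en-1-one (racemic), via (4-methoxybenzyl)ketene 5 (not isolated)
Conditions: neat or ca. 3 M in o-xylene, 120 °C, Ar, open to a bubbler; stopped as soon as 4 is consumed
Reagents that add atoms: none
Why: Retro-ene fragmentation followed by ketene–alkyne (2+2) cycloaddition, the classical thermal behaviour of 1-ethoxyalkynes: part of 4 expels ethylene through a six-membered transition state to give aldoketene 5, the benzyl-bearing nucleophilic alkyne carbon of unchanged 4 attacks the ketene carbonyl carbon and so fixes the 2,4-dibenzyl-3-ethoxy pattern, and the new C4 stereocentre forms racemic and is erased in step 6.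

**Step 3**
Reactants: 7 (2-bromoethyl)benzene
Product: 8 2-phenylethylmagnesium bromide (titrated THF solution)
Conditions: Mg turnings (1.2 equiv), crystal of iodine, THF, slow addition, 25–40 °C
Reagents that add atoms: magnesium [Mg]
Why: Grignard formation by insertion of magnesium into a primary alkyl bromide, with slow addition at moderate temperature to keep Wurtz coupling low.

**Step 4**
Reactants: 6 3-ethoxy-2,4-bis(4-methoxybenzyl)cyclobut-2-en-1-one; 8 2-phenylethylmagnesium bromide
Product: 10 3-ethoxy-2,4-bis(4-methoxybenzyl)-1-(2-phenylethyl)cyclobut-2-en-1-ol (mixture of diastereomers), via dichloro(2-phenylethyl)cerium 9 (not isolated)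
Conditions: anhydrous CeCl3 (1.6 equiv), THF, −78 °C, 8 (1.5 equiv); then 6, −78 → −20 °C; cold water/pH 7 buffer quench; crude product used directly
Reagents that add atoms: none
Why: Organocerium 1,2-addition to a ketone: transmetallation gives a strongly oxophilic, weakly basic nucleophile that adds to the hindered, electronically deactivated vinylogous-ester carbonyl rather than deprotonating or reducing it, and the new carbinol centre (attack expected mainly anti to the C4 benzyl group) needs no control because it becomes sp2 in step 5.

**Step 5**
Reactants: 10 3-ethoxy-2,4-bis(4-methoxybenzyl)-1-(2-phenylethyl)cyclobut-2-en-1-ol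
Product: 11 2,4-bis(4-methoxybenzyl)-3-(2-phenylethyl)cyclobut-2-en-1-one (racemic)
Conditions: 1 M aq. HCl, THF, 0 °C → rt
Reagents that add atoms: water O
Why: Acid-catalysed enol ether hydrolysis with 1,3-carbonyl transposition (the four-membered-ring counterpart of the Stork–Danheiser transposition): the tertiary allylic alcohol ionizes to an ethoxy-stabilized cyclobutenyl cation, water adds at the ethoxy-bearing carbon and ethanol leaves, so the carbonyl appears at the former C3, the phenethyl carbon becomes the β-carbon of the enone, and C4 stays racemic.

**Step 6**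
Reactants: 11 2,4-bis(4-methoxybenzyl)-3-(2-phenylethyl)cyclobut-2-en-1-one; 1 ethoxyacetylene
Product: 16 5-ethoxy-2,4-bis(4-methoxybenzyl)-3-(2-phenylethyl)phenol, via vinylketene 12 (not isolated), via 4-alkenylcyclobutenone 13 (not isolated), via dienylketene 14 (not isolated), via cyclohexadienone 15 (not isolated)
Conditions: 1 (4 equiv), toluene, sealed heavy-walled tube, 80 °C until 11 is consumed; vented, then 110 °C to finish the cascade
Reagents that add atoms: none
Why: Danheiser benzannulation, the established thermal reaction of cyclobutenones with alkoxyalkynes to give resorcinol monoethers, used here on a 2,3,4-trisubstituted cyclobutenone. Heating cleaves the C1–C4 bond of 11 by conrotatory 4π electrocyclic opening with the C4 benzyl group turning outward, and the ketene C=C of the resulting 12 combines with 1 in a (2+2) cycloaddition that closes the transient four-membered ring of 13 and lays down the arene bonds C1–C2 and C3–C4. Reversible 4π opening of 13 gives 14, and the central six-membered ring, the only ring that lasts, closes by 6π electrocyclization between the ketene carbon (arene C1) and the benzyl-bearing alkene terminus (arene C6). Dienone 15 keeps one hydrogen on C6 and tautomerizes irreversibly to 16, so the quaternary centre of 13 and the C6 centre of 15 form racemic, need no control and vanish on aromatization. The one selectivity required is the orientation of the (2+2) step: donation from oxygen puts the negative end of the triple bond of 1 on its unsubstituted carbon, which attacks the central electrophilic carbon of the ketene, so C2–H is placed between C1–OH and C3–OEt and C3 is tied to C4. Because 11 already carries the three carbon substituents in their final sequence, the arene is born fully substituted and no later C-benzylation has to be directed.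

**Step 7**
Reactants: 16 5-ethoxy-2,4-bis(4-methoxybenzyl)-3-(2-phenylethyl)phenol
Product: 17 4,6-bis(4-hydroxybenzyl)-5-(2-phenylethyl)benzene-1,3-diol (target CNP0361781.0)
Conditions: BBr3 (7 equiv, 1 M in CH2Cl2), CH2Cl2, −78 °C → rt; ice-water quench
Reagents that add atoms: none
Why: Lewis acid mediated cleavage of aryl alkyl ethers: BBr3 binds each ether oxygen and bromide removes the methyl or ethyl group by SN2, the diarylmethane C–C bonds and the saturated chain are inert at or below room temperature, and hydrolysis of the aryl borates should release the achiral tetraphenol 17.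

**Compound list**

| No. | Name | SMILES | Role |
|---|---|---|---|
| 1 | ethoxyacetylene | CCOC#C | starting material |
| 2 | 4-methoxybenzyl bromide | COc1ccc(CBr)cc1 | starting material |
| 3 | lithium ethoxyacetylide | [Li]C#COCC | intermediate |
| 4 | 1-ethoxy-3-(4-methoxyphenyl)prop-1-yne | CCOC#CCc1ccc(OC)cc1 | intermediate |
| 5 | (4-methoxybenzyl)ketene, 3-(4-methoxyphenyl)prop-1-en-1-one | O=C=CCc1ccc(OC)cc1 | intermediate |
| 6 | 3-ethoxy-2,4-bis(4-methoxybenzyl)cyclobut-2-en-1-one (racemic) | CCOC1=C(Cc2ccc(OC)cc2)C(=O)C1Cc1ccc(OC)cc1 | intermediate |
| 7 | (2-bromoethyl)benzene | BrCCc1ccccc1 | starting material |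
| 8 | 2-phenylethylmagnesium bromide | Br[Mg]CCc1ccccc1 | intermediate |
| 9 | dichloro(2-phenylethyl)cerium | Cl[Ce](Cl)CCc1ccccc1 | intermediate |
| 10 | 3-ethoxy-2,4-bis(4-methoxybenzyl)-1-(2-phenylethyl)cyclobut-2-en-1-ol (mixture of diastereomers) | CCOC1=C(Cc2ccc(OC)cc2)C(O)(CCc2ccccc2)C1Cc1ccc(OC)cc1 | intermediate |
| 11 | 2,4-bis(4-methoxybenzyl)-3-(2-phenylethyl)cyclobut-2-en-1-one (racemic) | O=C1C(Cc2ccc(OC)cc2)=C(CCc2ccccc2)C1Cc1ccc(OC)cc1 | intermediate |
| 12 | (3E)-2-(4-methoxybenzyl)-5-(4-methoxyphenyl)-3-(2-phenylethyl)penta-1,3-dien-1-one (vinylketene) | O=C=C(Cc1ccc(OC)cc1)/C(CCc1ccccc1)=C/Cc1ccc(OC)cc1 | intermediate |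
| 13 | 3-ethoxy-4-(4-methoxybenzyl)-4-[(2E)-1-(4-methoxyphenyl)-5-phenylpent-2-en-3-yl]cyclobut-2-en-1-one (racemic) | CCOC1=CC(=O)C1(Cc1ccc(OC)cc1)/C(CCc1ccccc1)=C/Cc1ccc(OC)cc1 | intermediate |
| 14 | (3E,5E)-3-ethoxy-4-(4-methoxybenzyl)-7-(4-methoxyphenyl)-5-(2-phenylethyl)hepta-1,3,5-trien-1-one (dienylketene) | O=C=C/C(OCC)=C(Cc1ccc(OC)cc1)\C(CCc1ccccc1)=C\Cc1ccc(OC)cc1 | intermediate |
| 15 | 3-ethoxy-4,6-bis(4-methoxybenzyl)-5-(2-phenylethyl)cyclohexa-2,4-dien-1-one (racemic) | CCOC1=CC(=O)C(Cc2ccc(OC)cc2)C(CCc2ccccc2)=C1Cc1ccc(OC)cc1 | intermediate |
| 16 | 5-ethoxy-2,4-bis(4-methoxybenzyl)-3-(2-phenylethyl)phenol | CCOc1cc(O)c(Cc2ccc(OC)cc2)c(CCc2ccccc2)c1Cc1ccc(OC)cc1 | intermediate |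
| 17 | 4,6-bis(4-hydroxybenzyl)-5-(2-phenylethyl)benzene-1,3-diol | Oc1ccc(Cc2c(O)cc(O)c(Cc3ccc(O)cc3)c2CCc2ccccc2)cc1 | target |

Total step count: 7
Longest linear sequence: 6 steps (steps 1, 2, 4, 5, 6, 7; step 3 is a one-step side branch)

**Steps most likely to fail**

**Step 6.**
- The crowded cyclobutenone may open more slowly than the alkyne is lost by retro-ene fragmentation, oligomerization or escape into the headspace.
- The vinylketene may then be drained by dimerization or by O-acylation of the phenol already formed. After inward rotation of the C4 benzyl group, it may also be drained by a 1,5-hydrogen shift.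
- The cascade may also stall before the second ring opening.
- The fallback sets out from 8 and 2 and comes back at 17. The central ring is bought and substituted instead of being built.
  - Kumada coupling of 8 with commercial 1-bromo-3,5-dimethoxybenzene F1 (NiCl2(dppp) cat., THF) should give 1,3-dimethoxy-5-(2-phenylethyl)benzene F2.
  - Two equivalents of NBS in MeCN should brominate the two positions flanking the chain, each ortho to one methoxy group and para to the other. This gives 2,4-dibromo-1,5-dimethoxy-3-(2-phenylethyl)benzene F3.
  - Zinc insertion into 2 (Zn dust, LiCl, THF, 0 °C) gives 4-methoxybenzylzinc bromide F4.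
  - Double Negishi coupling of F3 with F4 (Pd(OAc)2, SPhos, THF, 60 °C) should give 1,5-dimethoxy-2,4-bis(4-methoxybenzyl)-3-(2-phenylethyl)benzene F5.
  - BBr3 under the conditions of step 7 then cleaves the four methyl ethers to 17.

**Step 2.**
- At 120 °C the ketene may dimerize with itself.
- The product may open thermally and capture a third molecule of ynol ether, which is a premature benzannulation.
- The skipped ynol ether may drift to its allenyl isomer.
- The fallback sets out from 4 and comes back at 6. The ketene is no longer drawn from the ynol ether by pericyclic fragmentation. Instead it is made by dehydrochlorination at ambient temperature.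
  - Commercial 3-(4-methoxyphenyl)propanoyl chloride F6 is added slowly to 4 and Et3N in Et2O or toluene at rt.
  - This generates 5 in low concentration in the presence of its trap, so that the same (2+2) cycloaddition should give 6 and every molecule of 4 serves as ketenophile.

**Step 1.**
- A prototropic shift of the propargylic–benzylic CH2 under basic conditions is possible.
- The labile bromide may undergo homocoupling or self-condensation.
- The ynol ether may be hydrated on acidic supports.
- The fallback sets out from 3 and comes back at 4. Nucleophilic substitution is replaced by a cross-coupling of a far less basic organometal.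
  - Compound 3 is transmetallated with ZnCl2 (THF, −78 → 0 °C) to chloro(ethoxyethynyl)zinc F7.
  - F7 is joined to 2 by Negishi alkynyl–benzyl coupling (PdCl2(DPEphos) cat., THF, rt).

**Further compounds**

F1 | step 6 | 1-bromo-3,5-dimethoxybenzene | COc1cc(Br)cc(OC)c1
F2 | step 6 | 1,3-dimethoxy-5-(2-phenylethyl)benzene | COc1cc(CCc2ccccc2)cc(OC)c1
F3 | step 6 | 2,4-dibromo-1,5-dimethoxy-3-(2-phenylethyl)benzene | COc1cc(OC)c(Br)c(CCc2ccccc2)c1Br
F4 | step 6 | 4-methoxybenzylzinc bromide | COc1ccc(C[Zn]Br)cc1
F5 | step 6 | 1,5-dimethoxy-2,4-bis(4-methoxybenzyl)-3-(2-phenylethyl)benzene | COc1cc(OC)c(Cc2ccc(OC)cc2)c(CCc2ccccc2)c1Cc1ccc(OC)cc1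
F6 | step 2 | 3-(4-methoxyphenyl)propanoyl chloride | COc1ccc(CCC(=O)Cl)cc1
F7 | step 1 | chloro(ethoxyethynyl)zinc | CCOC#C[Zn]Cl
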